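Watch where the product stops, and read that stop against the partner you charged.

| setting | north | south | blue | red | grey | teal |
|---|---|---|---|---|---|---|
| substrate | 10 mM | 10 mM | 10 mM | 10 mM | 10 mM | 10 mM |
| partner | 0.50 equiv | 0.75 equiv | 1.00 equiv | 1.00 equiv | 1.00 equiv | 1.00 equiv |
| protic impurity | 0.50 mM | 0.50 mM | 0.500 mM | 0.500 mM | 0.500 mM | 0.500 mM |
| temperature | −5 °C | 38 °C | 75 °C | 50 °C | 25 °C | 0 °C |
| remark | run made earlier | run made earlier |  |  |  |  |
| time |  |  | 1.0 h | 1.0 h | 1.0 h | 1.0 h |

| run | time / h | product / % |
|---|---|---|
| north | 4.00 | 16.7 |
| north | 8.00 | 29.0 |
| north | 10.0 | 33.4 |
| north | 20.0 | 42.7 |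
| north | 40.0 | 44.9 |
| north | 48.0 | 44.3 |
| south | 0.417 | 59.1 |
| south | 1.33 | 70.2 |
| south | 2.00 | 70.7 |
| south | 3.00 | 71.4 |
| south | 5.00 | 71.3 |
| south | 6.00 | 71.3 |

(readings scatter by 0.3 percentage points)

- the numbers in the tables scatter by 0.3 percentage points (one standard deviation)

- which flask leads in amount of product, in percent of the substrate charged ("all alike" within 1.5 percentage points) (blue / red / grey / teal / all alike)
- how much product is there at the end, in percent of the substrate charged: blue
- how much product is there at the end, in percent of the substrate charged: red
- how much product is there at the end, in percent of the substrate charged: grey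
- how much product is there at the end, in percent of the substrate charged: teal

I laid the two earlier runs side by side, since they look nearly the same: equal substrate, equal protic impurity, and product flattening in both. The north run levelled off with a reading of 44.9% and the south run with a reading of 71.3%. In each, partner was the limiting reagent, its charge of 5.00 mM in north and 7.50 mM in south being less than the substrate. The south run stopped 0.370 mM short of its partner charge, and the north run 0.510 mM short. I called this shortfall, c(partner) charged minus c(product) on the plateau, the toll. The north toll was about the 0.50 mM of impurity charged, so I read it as partner lost to the impurity, and the south toll, at 38 °C, was smaller. The two runs ended apart because their partner charges differ by 2.50 mM, far more than their tolls differ.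

For the new flasks, at 1.00 equiv of partner, I took the south toll, read at 38 °C, and got 96.3% of the substrate charged as my estimate of the stop. I expected blue, the hottest flask, to come closest to it, since the south run, warmer and richer in partner, had 59.1% at 0.417 h while north had 33.4% at 10.0 h.

The forecast, made from the same two runs, named blue, with 96% for blue, 92.3% for red, 72% for grey and 20% for teal, and it said: “Impurity therefore competes less well when hot.”

The flasks gave 96.5% in blue, 91.7% in red, 75.4% in grey and 9.54% in teal, so blue led.

    partner → second intermediate (k = 0.00150 /s, Ea = 77.0 kJ/mol)
    substrate → open intermediate (k = 0.0180 /s, Ea = 79.0 kJ/mol)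
    partner + protic impurity → quenched reagent (k = 0.710 /M/s, Ea = 40.0 kJ/mol)
    open intermediate + second intermediate → product (k = 0.130 /M/s, Ea = 38.0 kJ/mol)
    (constants at 25 °C)

Blue's shortfall at 1.00 h came to 0.352 mM, a little below the south toll, but blue had not stopped, for its product reached 97.9% at 10.0 h; at 1.00 h blue held 0.210 mM of quenched reagent and 0.142 mM of second intermediate, which together make up that shortfall. The same subtraction on the blue flask charged with 0.250 equiv of partner gives a toll of 0.0632 mM, and that flask held 0.0632 mM of quenched reagent with 0 mM of second intermediate.

Readings and results were generated by integration for substances that don't exist; noise was put on by code.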